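Ring A is made last. The target's ring A is a resorcinol whose two oxygens (at C5 and C7) are 1,3 to each other and which shares the C4a–C8a bond with the pyranone ring C; a vinylketene–alkyne benzannulation delivers exactly this pattern. A fully substituted 4-pyranone that already carries the C3 oxygen and ring B, and a diazoacetyl group at the future C8a, is photolysed with (triisopropylsilyloxy)ethyne: Wolff rearrangement, [2+2] addition, four-electron ring opening and 6π ring closure form C5–C6, C7–C8 and C4a–C5 in one flask and leave O7 silylated, O5 free and chelated. Ring B arrives by Suzuki coupling with its 4'-oxygen marked by a 4-methoxybenzyl group for later sulfation.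

Key step: step 12

Assumption: the target is taken as the free hydrogen sulfate as drawn; it is released from its potassium salt only in the last operation, because aryl hydrogen sulfates hydrolyse on storage.
Abbreviation: Ar = 3-(benzyloxy)-4-[(4-methoxybenzyl)oxy]phenyl.

Step 1
Reactants: 1 kojic acid (5-hydroxy-2-(hydroxymethyl)-4H-pyran-4-one)
Product: 2 6-bromokojic acid (2-bromo-3-hydroxy-6-(hydroxymethyl)-4H-pyran-4-one)
Conditions: NBS, DMF, 0 → 20 °C
Reagents that add atoms: N-bromosuccinimide, O=C1CCC(=O)N1Br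
Why: Electrophilic bromination of the enolic 3-hydroxy-4-pyranone should occur at the ring carbon next to the hydroxyl (C6 of kojic acid), the site where kojic acid also reacts in Mannich and aldol reactions.

Step 2
Reactants: 2 6-bromokojic acid
Product: 3 3-(benzyloxy)-2-bromo-6-(hydroxymethyl)-4H-pyran-4-one
Conditions: BnBr, K2CO3, DMF, 20 °C
Reagents that add atoms: benzyl bromide, BrCc1ccccc1
Why: Williamson etherification, in which K2CO3 deprotonates only the acidic enolic hydroxyl, so the primary alcohol should stay free.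

Step 3
Reactants: 4 2-(benzyloxy)phenol
Product: 5 2-(benzyloxy)-4-bromophenol
Conditions: NBS, MeCN, 0 °C
Reagents that add atoms: N-bromosuccinimide, O=C1CCC(=O)N1Br
Why: Electrophilic aromatic bromination should go para to the free hydroxyl, the strongest director on the ring, as it does with guaiacol.

Step 4
Reactants: 5 2-(benzyloxy)-4-bromophenol
Product: 6 2-(benzyloxy)-4-bromo-1-[(4-methoxybenzyl)oxy]benzene
Conditions: 4-methoxybenzyl chloride, K2CO3, Bu4NI (cat.), DMF, 50 °C
Reagents that add atoms: 4-methoxybenzyl chloride, COc1ccc(CCl)cc1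
Why: Williamson etherification of the phenoxide puts the oxidatively removable group on the oxygen that becomes O4'.

Step 5
Reactants: 6 2-(benzyloxy)-4-bromo-1-[(4-methoxybenzyl)oxy]benzene
Product: 7 2-Ar-4,4,5,5-tetramethyl-1,3,2-dioxaborolane
Conditions: B2pin2, PdCl2(dppf), KOAc, 1,4-dioxane, 85 °C
Reagents that add atoms: bis(pinacolato)diboron, CC1(C)OB(OC1(C)C)B1OC(C)(C)C(C)(C)O1
Why: Miyaura borylation of an electron-rich aryl bromide under weakly basic conditions that both benzylic ethers tolerate.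

Step 6
Reactants: 3 3-(benzyloxy)-2-bromo-6-(hydroxymethyl)-4H-pyran-4-one; 7 2-Ar-4,4,5,5-tetramethyl-1,3,2-dioxaborolane
Product: 8 2-Ar-3-(benzyloxy)-6-(hydroxymethyl)-4H-pyran-4-one
Conditions: Pd(PPh3)4, K2CO3, 1,4-dioxane–H2O, 85 °C
Reagents that add atoms: none
Why: Suzuki–Miyaura coupling, in which the 2-bromo-4-pyranone behaves as a vinylogous acyl bromide that adds readily to zerovalent palladium, while the carbonate base is mild enough to spare the pyranone ring.

Step 7
Reactants: 8 2-Ar-3-(benzyloxy)-6-(hydroxymethyl)-4H-pyran-4-one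
Product: 9 6-Ar-5-(benzyloxy)-4-oxo-4H-pyran-2-carboxylic acid
Conditions: TEMPO (cat.), PhI(OAc)2, MeCN–H2O, 20 °C
Reagents that add atoms: water, O
Why: Oxoammonium (TEMPO) oxidation of the primary alcohol through the aldehyde hydrate to the acid runs near neutrality, so benzyl and 4-methoxybenzyl ethers should survive where chromic acid would endanger them.

Step 8
Reactants: 9 6-Ar-5-(benzyloxy)-4-oxo-4H-pyran-2-carboxylic acid
Product: 11 6-Ar-5-(benzyloxy)-2-(diazoacetyl)-4H-pyran-4-one, via mixed anhydride 10 (not isolated)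
Conditions: ClCO2Et, Et3N, THF, −10 °C; then Me3SiCHN2, MeCN, 0 → 20 °C
Reagents that add atoms: (trimethylsilyl)diazomethane, C[Si](C)(C)C=[N+]=[N-]
Why: Arndt–Eistert-type acylation of a diazoalkane, in which the reagent attacks the more electrophilic pyranoyl carbonyl of the mixed anhydride and the silyl group is lost to the carbonate leaving group, with no strong acid and no diazomethane gas.

Step 9
Reactants: 12 tetrahydrofuran; 13 triisopropylsilyl trifluoromethanesulfonate
Product: 15 triisopropyl(vinyloxy)silane, via lithium ethenolate 14 (not isolated)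
Conditions: n-BuLi, THF (reactant and solvent), 25 °C; then 13, −78 → 20 °C
Reagents that add atoms: none
Why: Metalation of tetrahydrofuran at C2 is followed by cycloreversion to ethene and the lithium enolate of acetaldehyde, which the hard silyl triflate traps on oxygen (silyl enol ether formation).

Step 10
Reactants: 15 triisopropyl(vinyloxy)silane
Product: 17 (Z)-(2-bromovinyloxy)triisopropylsilane, via dibromo ether 16 (not isolated)
Conditions: Br2, CH2Cl2, −78 °C; then Et3N, −78 → 20 °C
Reagents that add atoms: bromine, BrBr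
Why: Bromination–dehydrobromination, the classical route to β-bromovinyl ethers: the racemic α-bromo ether 16 loses HBr to the amine and should give mainly the Z alkene (oxygen and bromine cis), the geometry being set in the elimination and erased again in step 11.

Step 11
Reactants: 17 (Z)-(2-bromovinyloxy)triisopropylsilane
Product: 19 (triisopropylsilyloxy)ethyne, via lithium ethynide 18 (not isolated)
Conditions: LiN(i-Pr)2 (2.2 equiv), THF, −78 °C; then H2O, −78 → 0 °C
Reagents that add atoms: none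
Why: Base-induced dehydrobromination of a β-bromovinyl ether, the way alkoxyacetylenes are classically made; the second equivalent of base holds the product as its acetylide until the quench, and the bulky silyl group should suppress migration of silicon from oxygen to carbon.

Step 12
Reactants: 11 6-Ar-5-(benzyloxy)-2-(diazoacetyl)-4H-pyran-4-one; 19 (triisopropylsilyloxy)ethyne
Product: 24 3,3'-di-O-benzyl-4'-O-(4-methoxybenzyl)-7-O-(triisopropylsilyl)quercetin, via pyranonylketene 20 (not isolated), via siloxycyclobutenone 21 (not isolated), via dienylketene 22 (not isolated), via dienone tautomer 23 (not isolated)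
Conditions: 19 (2.5 equiv), ClCH2CH2Cl (degassed), 450 nm LED, 20 °C; then 80 °C (dark)
Reagents that add atoms: none
Why: Proposed new method: the closest known reaction type is the Danheiser benzannulation of aryl, heteroaryl and alkenyl α-diazo ketones with siloxyalkynes by way of a photochemical Wolff rearrangement, and the new element is a 4-pyranone C2=C3 bond in the role of the vinyl unit, which should be at least as willing as a furan or benzene C=C because little aromaticity is lost. Light of 450 nm should be absorbed by the diazo ketone but not by the pyranone or the flavonol product (ultraviolet lamps would trigger pyranone photochemistry); loss of N2 with migration of the pyranonyl group gives ketene 20, whose central carbon is attacked by the unsubstituted, electron-rich carbon of 19 to close cyclobutenone 21 in a [2+2] addition (bonds C5–C6 and C7–C8 in flavone numbering). On heating, 21 opens in a four-electron electrocyclic step to dienylketene 22, ring A closes by a thermal disrotatory 6π-electrocyclisation between the ketene carbon and the pyranone C–H carbon (bond C4a–C5), and dienone 23 enolises to the phenol, driven by aromaticity and by the hydrogen bond from O5–H to the C4 carbonyl. No stereocentre survives: the sp3 carbons of 21 and 23 are both planarised on the way to 24. The selectivity needed is the orientation of the ketene–alkyne addition, and the silyloxy group secures it by polarising the triple bond, so that the silyl ether ends at C7 and the free hydroxyl at C5 in a 1,3 relationship; ring closure has no choice, since only one carbon next to the ketene-bearing carbon of the pyranone carries hydrogen.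

Step 13
Reactants: 24 3,3'-di-O-benzyl-4'-O-(4-methoxybenzyl)-7-O-(triisopropylsilyl)quercetin
Product: 25 3,3'-di-O-benzyl-7-O-(triisopropylsilyl)quercetin
Conditions: DDQ, CH2Cl2–pH 7 buffer, 0 → 20 °C
Reagents that add atoms: none
Why: Oxidative cleavage of a 4-methoxybenzyl ether by DDQ (hydride abstraction, then hydrolysis of the oxocarbenium ion) should free only O4', since plain benzyl ethers, the silyl ether and the chelated 5-hydroxyl are not oxidised under these conditions.

Step 14
Reactants: 25 3,3'-di-O-benzyl-7-O-(triisopropylsilyl)quercetin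
Product: 27 potassium 3,3'-di-O-benzylquercetin 4'-sulfate, via pyridinium sulfate 26 (not isolated)
Conditions: SO3·pyridine, pyridine, 20 °C; MeOH; then KF, MeOH, 20 °C
Reagents that add atoms: sulfur trioxide–pyridine complex, O=S(=O)([O-])[n+]1ccccc1; potassium fluoride, [K+].[F-]
Why: O-sulfation of a phenol with SO3·pyridine should touch only the 4'-hydroxyl, because the 5-hydroxyl is held in a hydrogen bond to the C4 carbonyl; once methanol has destroyed the excess reagent, fluoride cleaves the labile 7-O-silyl ether (an acidic phenol is the leaving group) and supplies the potassium counter-ion.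

Step 15
Reactants: 27 potassium 3,3'-di-O-benzylquercetin 4'-sulfate
Product: 29 quercetin 4'-O-sulfate (target), via potassium salt 28 (not isolated)
Conditions: H2 (1 atm), Pd/C, MeOH–THF–H2O, 20 °C; filter; then HCl (1 equiv, aq.), 0 °C, C18 desalting
Reagents that add atoms: none
Why: Hydrogenolysis of the two benzyl ethers over Pd/C should leave the aryl sulfate, the C2=C3 bond and the carbonyl untouched, and one equivalent of acid in the cold converts the potassium salt to the hydrogen sulfate.

Compound list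
1 | kojic acid, 5-hydroxy-2-(hydroxymethyl)-4H-pyran-4-one | O=c1cc(CO)occ1O | starting material
2 | 6-bromokojic acid, 2-bromo-3-hydroxy-6-(hydroxymethyl)-4H-pyran-4-one | O=c1cc(CO)oc(Br)c1O | intermediate
3 | 3-(benzyloxy)-2-bromo-6-(hydroxymethyl)-4H-pyran-4-one | O=c1cc(CO)oc(Br)c1OCc1ccccc1 | intermediate
4 | 2-(benzyloxy)phenol | Oc1ccccc1OCc1ccccc1 | starting material
5 | 2-(benzyloxy)-4-bromophenol | Oc1ccc(Br)cc1OCc1ccccc1 | intermediate
6 | 2-(benzyloxy)-4-bromo-1-[(4-methoxybenzyl)oxy]benzene | COc1ccc(COc2ccc(Br)cc2OCc2ccccc2)cc1 | intermediate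
7 | 2-[3-(benzyloxy)-4-[(4-methoxybenzyl)oxy]phenyl]-4,4,5,5-tetramethyl-1,3,2-dioxaborolane | COc1ccc(COc2ccc(B3OC(C)(C)C(C)(C)O3)cc2OCc2ccccc2)cc1 | intermediate
8 | 3-(benzyloxy)-2-[3-(benzyloxy)-4-[(4-methoxybenzyl)oxy]phenyl]-6-(hydroxymethyl)-4H-pyran-4-one | O=c1cc(CO)oc(-c2ccc(OCc3ccc(OC)cc3)c(OCc3ccccc3)c2)c1OCc1ccccc1 | intermediate
9 | 5-(benzyloxy)-6-[3-(benzyloxy)-4-[(4-methoxybenzyl)oxy]phenyl]-4-oxo-4H-pyran-2-carboxylic acid | O=C(O)c1cc(=O)c(OCc2ccccc2)c(-c2ccc(OCc3ccc(OC)cc3)c(OCc3ccccc3)c2)o1 | intermediate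
10 | mixed carbonic anhydride of 9 with ethyl hydrogen carbonate | CCOC(=O)OC(=O)c1cc(=O)c(OCc2ccccc2)c(-c2ccc(OCc3ccc(OC)cc3)c(OCc3ccccc3)c2)o1 | intermediate
11 | 5-(benzyloxy)-6-[3-(benzyloxy)-4-[(4-methoxybenzyl)oxy]phenyl]-2-(diazoacetyl)-4H-pyran-4-one | [N-]=[N+]=CC(=O)c1cc(=O)c(OCc2ccccc2)c(-c2ccc(OCc3ccc(OC)cc3)c(OCc3ccccc3)c2)o1 | intermediate
12 | tetrahydrofuran | C1CCOC1 | starting material
13 | triisopropylsilyl trifluoromethanesulfonate | CC(C)[Si](OS(=O)(=O)C(F)(F)F)(C(C)C)C(C)C | starting material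
14 | lithium ethenolate (lithium enolate of acetaldehyde) | [Li+].[O-]C=C | intermediate
15 | triisopropyl(vinyloxy)silane | C=CO[Si](C(C)C)(C(C)C)C(C)C | intermediate
16 | (1,2-dibromoethoxy)triisopropylsilane, racemic | BrCC(Br)O[Si](C(C)C)(C(C)C)C(C)C | intermediate
17 | (Z)-(2-bromovinyloxy)triisopropylsilane | Br/C=C\O[Si](C(C)C)(C(C)C)C(C)C | intermediate
18 | lithium (triisopropylsilyloxy)ethynide | [Li]C#CO[Si](C(C)C)(C(C)C)C(C)C | intermediate
19 | (triisopropylsilyloxy)ethyne | C#CO[Si](C(C)C)(C(C)C)C(C)C | intermediate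
20 | 5-(benzyloxy)-6-Ar-2-(2-oxoethenyl)-4H-pyran-4-one (pyranonylketene) | O=C=Cc1cc(=O)c(OCc2ccccc2)c(-c2ccc(OCc3ccc(OC)cc3)c(OCc3ccccc3)c2)o1 | intermediate
21 | 5-(benzyloxy)-6-Ar-2-[4-oxo-2-(triisopropylsilyloxy)cyclobut-2-en-1-yl]-4H-pyran-4-one, racemic | O=C1C=C(O[Si](C(C)C)(C(C)C)C(C)C)C1c1cc(=O)c(OCc2ccccc2)c(-c2ccc(OCc3ccc(OC)cc3)c(OCc3ccccc3)c2)o1 | intermediate
22 | 5-(benzyloxy)-6-Ar-2-[(1E)-4-oxo-2-(triisopropylsilyloxy)buta-1,3-dien-1-yl]-4H-pyran-4-one (ketenyl and pyranonyl groups cis) | O=C=C/C(O[Si](C(C)C)(C(C)C)C(C)C)=C\c1cc(=O)c(OCc2ccccc2)c(-c2ccc(OCc3ccc(OC)cc3)c(OCc3ccccc3)c2)o1 | intermediate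
23 | 3-(benzyloxy)-2-Ar-7-(triisopropylsilyloxy)-4aH-chromene-4,5-dione, racemic at C4a (keto tautomer of 24) | O=C1C=C(O[Si](C(C)C)(C(C)C)C(C)C)C=C2OC(-c3ccc(OCc4ccc(OC)cc4)c(OCc4ccccc4)c3)=C(OCc3ccccc3)C(=O)C12 | intermediate
24 | 3,3'-di-O-benzyl-4'-O-(4-methoxybenzyl)-7-O-(triisopropylsilyl)quercetin | O=c1c(OCc2ccccc2)c(-c2ccc(OCc3ccc(OC)cc3)c(OCc3ccccc3)c2)oc2cc(O[Si](C(C)C)(C(C)C)C(C)C)cc(O)c12 | intermediate
25 | 3,3'-di-O-benzyl-7-O-(triisopropylsilyl)quercetin | O=c1c(OCc2ccccc2)c(-c2ccc(O)c(OCc3ccccc3)c2)oc2cc(O[Si](C(C)C)(C(C)C)C(C)C)cc(O)c12 | intermediate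
26 | pyridinium 3,3'-di-O-benzyl-7-O-(triisopropylsilyl)quercetin 4'-sulfate | O=c1c(OCc2ccccc2)c(-c2ccc(OS(=O)(=O)[O-])c(OCc3ccccc3)c2)oc2cc(O[Si](C(C)C)(C(C)C)C(C)C)cc(O)c12.c1cc[nH+]cc1 | intermediate
27 | potassium 3,3'-di-O-benzylquercetin 4'-sulfate | O=c1c(OCc2ccccc2)c(-c2ccc(OS(=O)(=O)[O-])c(OCc3ccccc3)c2)oc2cc(O)cc(O)c12.[K+] | intermediate
28 | potassium quercetin 4'-sulfate | O=c1c(O)c(-c2ccc(OS(=O)(=O)[O-])c(O)c2)oc2cc(O)cc(O)c12.[K+] | intermediate
29 | quercetin 4'-O-sulfate (hydrogen sulfate) | O=c1c(O)c(-c2ccc(OS(=O)(=O)O)c(O)c2)oc2cc(O)cc(O)c12 | target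

Total step count: 15 steps.
Longest linear sequence: 10 steps (steps 3, 4, 5, 6, 7, 8, 12, 13, 14 and 15).

Steps most likely to fail

1. Step 12 (bears the label).
- What may go wrong: the electron-poor pyranonyl group may migrate sluggishly in the Wolff step; the ketene may be lost to dimerisation or adventitious water before the alkyne captures it; the diazo ketone may add to the alkyne as a dipole; the six-electron closure onto the pyranone carbon may fail.
- Fallback (known chemistry; ring A is bought and ring C is closed classically): it sets out from aryl bromide 6 and returns at potassium salt 28, which the acidification of step 15 converts to 29.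
- Bromine–lithium exchange (n-BuLi, THF, −78 °C) and formylation with DMF give 3-(benzyloxy)-4-[(4-methoxybenzyl)oxy]benzaldehyde F1.
- Claisen–Schmidt condensation with commercial 1-[2,4-bis(benzyloxy)-6-hydroxyphenyl]ethanone (KOH, EtOH) gives (E)-1-[2,4-bis(benzyloxy)-6-hydroxyphenyl]-3-[3-(benzyloxy)-4-[(4-methoxybenzyl)oxy]phenyl]prop-2-en-1-one F2.
- Algar–Flynn–Oyamada oxidation (H2O2, NaOH, MeOH–THF) closes ring C to 5,7,3'-tri-O-benzyl-4'-O-(4-methoxybenzyl)quercetin F3; aurone formation is the known competing path for such chalcones and would cost material.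
- BnBr and K2CO3 in DMF give 3,5,7,3'-tetra-O-benzyl-4'-O-(4-methoxybenzyl)quercetin F4.
- DDQ frees O4' to give 3,5,7,3'-tetra-O-benzylquercetin F5.
- SO3·pyridine, then KHCO3, gives potassium 3,5,7,3'-tetra-O-benzylquercetin 4'-sulfate F6.
- Hydrogenolysis of the four benzyl ethers over Pd/C delivers 28.

2. Step 8.
- What may go wrong: the diazoalkane may attack the carbonate carbonyl or the electron-poor pyranone double bond; the mixed anhydride may collapse to the symmetrical anhydride before acylation.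
- Fallback (diazo transfer in place of acylation of a diazoalkane): it sets out from alcohol 8, so it also replaces step 7, and returns at diazo ketone 11.
- MnO2 in CH2Cl2 gives 5-(benzyloxy)-6-Ar-4-oxo-4H-pyran-2-carbaldehyde F7.
- MeMgBr in THF at −78 °C gives racemic 3-(benzyloxy)-2-Ar-6-(1-hydroxyethyl)-4H-pyran-4-one F8.
- Dess–Martin periodinane gives 2-acetyl-5-(benzyloxy)-6-Ar-4H-pyran-4-one F9.
- LiN(SiMe3)2 and CF3CO2CH2CF3 at −78 °C give 1-[5-(benzyloxy)-6-Ar-4-oxo-4H-pyran-2-yl]-4,4,4-trifluorobutane-1,3-dione F10, which is not isolated.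
- Methanesulfonyl azide with Et3N and H2O in MeCN effects detrifluoroacetylative diazo transfer to 11.

3. Step 14.
- What may go wrong: the 7-O-silyl group may be lost early in pyridine, or sulfur trioxide may be incompletely destroyed before fluoride is added; either would let sulfation spread to O7. Separation of the polar salt from inorganic material may also be difficult.
- Fallback (sulfur introduced as a neutral, chromatographable diester, with desilylation when no sulfating agent is present): it sets out from 25 and returns at 29.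
- 2,2,2-Trichloroethyl chlorosulfate with Et3N and DMAP in THF gives 3,3'-di-O-benzyl-7-O-(triisopropylsilyl)quercetin 4'-(2,2,2-trichloroethyl sulfate) F11.
- HF·pyridine in THF gives 3,3'-di-O-benzylquercetin 4'-(2,2,2-trichloroethyl sulfate) F12.
- Pd/C with HCO2NH4 in MeOH removes the trichloroethyl group and both benzyl ethers to give ammonium quercetin 4'-sulfate F13.
- One equivalent of HCl at 0 °C gives 29.

Further compounds
F1 | step 12 | 3-(benzyloxy)-4-[(4-methoxybenzyl)oxy]benzaldehyde | COc1ccc(COc2ccc(C=O)cc2OCc2ccccc2)cc1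
F2 | step 12 | (E)-1-[2,4-bis(benzyloxy)-6-hydroxyphenyl]-3-[3-(benzyloxy)-4-[(4-methoxybenzyl)oxy]phenyl]prop-2-en-1-one | COc1ccc(COc2ccc(/C=C/C(=O)c3c(O)cc(OCc4ccccc4)cc3OCc3ccccc3)cc2OCc2ccccc2)cc1
F3 | step 12 | 5,7,3'-tri-O-benzyl-4'-O-(4-methoxybenzyl)quercetin | COc1ccc(COc2ccc(-c3oc4cc(OCc5ccccc5)cc(OCc5ccccc5)c4c(=O)c3O)cc2OCc2ccccc2)cc1
F4 | step 12 | 3,5,7,3'-tetra-O-benzyl-4'-O-(4-methoxybenzyl)quercetin | COc1ccc(COc2ccc(-c3oc4cc(OCc5ccccc5)cc(OCc5ccccc5)c4c(=O)c3OCc3ccccc3)cc2OCc2ccccc2)cc1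
F5 | step 12 | 3,5,7,3'-tetra-O-benzylquercetin | O=c1c(OCc2ccccc2)c(-c2ccc(O)c(OCc3ccccc3)c2)oc2cc(OCc3ccccc3)cc(OCc3ccccc3)c12
F6 | step 12 | potassium 3,5,7,3'-tetra-O-benzylquercetin 4'-sulfate | O=c1c(OCc2ccccc2)c(-c2ccc(OS(=O)(=O)[O-])c(OCc3ccccc3)c2)oc2cc(OCc3ccccc3)cc(OCc3ccccc3)c12.[K+]
F7 | step 8 | 5-(benzyloxy)-6-[3-(benzyloxy)-4-[(4-methoxybenzyl)oxy]phenyl]-4-oxo-4H-pyran-2-carbaldehyde | O=Cc1cc(=O)c(OCc2ccccc2)c(-c2ccc(OCc3ccc(OC)cc3)c(OCc3ccccc3)c2)o1
F8 | step 8 | 3-(benzyloxy)-2-[3-(benzyloxy)-4-[(4-methoxybenzyl)oxy]phenyl]-6-(1-hydroxyethyl)-4H-pyran-4-one, racemic | CC(O)c1cc(=O)c(OCc2ccccc2)c(-c2ccc(OCc3ccc(OC)cc3)c(OCc3ccccc3)c2)o1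
F9 | step 8 | 2-acetyl-5-(benzyloxy)-6-[3-(benzyloxy)-4-[(4-methoxybenzyl)oxy]phenyl]-4H-pyran-4-one | CC(=O)c1cc(=O)c(OCc2ccccc2)c(-c2ccc(OCc3ccc(OC)cc3)c(OCc3ccccc3)c2)o1
F10 | step 8 | 1-[5-(benzyloxy)-6-[3-(benzyloxy)-4-[(4-methoxybenzyl)oxy]phenyl]-4-oxo-4H-pyran-2-yl]-4,4,4-trifluorobutane-1,3-dione | O=C(CC(=O)c1cc(=O)c(OCc2ccccc2)c(-c2ccc(OCc3ccc(OC)cc3)c(OCc3ccccc3)c2)o1)C(F)(F)F
F11 | step 14 | 3,3'-di-O-benzyl-7-O-(triisopropylsilyl)quercetin 4'-(2,2,2-trichloroethyl sulfate) | O=c1c(OCc2ccccc2)c(-c2ccc(OS(=O)(=O)OCC(Cl)(Cl)Cl)c(OCc3ccccc3)c2)oc2cc(O[Si](C(C)C)(C(C)C)C(C)C)cc(O)c12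
F12 | step 14 | 3,3'-di-O-benzylquercetin 4'-(2,2,2-trichloroethyl sulfate) | O=c1c(OCc2ccccc2)c(-c2ccc(OS(=O)(=O)OCC(Cl)(Cl)Cl)c(OCc3ccccc3)c2)oc2cc(O)cc(O)c12
F13 | step 14 | ammonium quercetin 4'-sulfate | O=c1c(O)c(-c2ccc(OS(=O)(=O)[O-])c(O)c2)oc2cc(O)cc(O)c12.[NH4+]
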